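## Analysis of the target

The target is a pulvinone: a 4-hydroxyfuran-2(5H)-one (tetronic acid, ring C: O1, C2, C3, C4, C5). C3 carries a 7-hydroxy-2,2-dimethylchroman-6-yl group (benzene ring A fused to dihydropyran ring B). C5 carries a Z-configured exocyclic C5=C6 benzylidene whose arene (ring D) is a phenol with an ortho (2R)-3,3-dimethyloxiran-2-ylmethyl side chain.

There is one stereocentre, the oxirane CH (R), and one stereogenic double bond (C5=C6, ring D cis to O1). They are far apart and do not influence each other, so the stereocentre has to come from reagent control.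

Both side chains are prenyl units in different end states: one is cyclised onto its phenol as ring B, the other is epoxidised and left open next to a free phenol. They therefore have to be processed on separate fragments.

The sensitive groups are:
- the trisubstituted epoxide, which the neighbouring phenol can open (5-exo or 6-endo) under acid or base;
- the tetronic acid, an internal acid of carboxylic strength and an enolate-like nucleophile towards oxidants;
- the Z-ylidene.

The difficulty is ring C, a fully substituted five-membered ring with defined alkene geometry between two different electron-rich arenes, and an endgame that must free three acidic hydroxyls without touching the epoxide.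

The feature that invites a bold move lies in ring C itself. C2, bonded to O1 and the carbonyl oxygen, stands at the oxidation level of carbon dioxide and sits between the enolisable benzylic carbon C3 and O1. The unit O1–C5=C6 is the anti adduct of an oxygen nucleophile to an aryl alkyne. Ring C can thus be made by inserting CO2 into an acyclic 1,4-diarylbut-3-yn-2-one, which forms C2–C3 and O1–C5 and fixes the C5=C6 geometry in one operation.

## Retrosynthetic reasoning

Target 24 is traced back to its bis(triisopropylsilyl) ether 23 by cutting the two aryl O–Si bonds. The epoxide is kept in 23, because a late epoxidation would have to choose between the prenyl alkene, the tetronate and free phenols under basic oxidising conditions. The forward step must release the phenols near neutrality so that the ring D phenol does not open the oxirane.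

Ring C of 23 is cut at C2–C3 and O1–C5. This removes C2 as carbon dioxide 20 and turns C5=C6 back into the triple bond of ynone 19 (through carboxylate 21 and alkenylsilver 22). The cut is made here because C2 has the oxidation level of 20, C3–H of 19 is doubly activated (benzylic and alpha to the ketone), and the alkyne encodes the Z geometry mechanistically. The gain is an acyclic precursor without ring C and without any alkene geometry to control. The forward reaction has to carboxylate at carbon, close 5-exo and not 6-endo, add anti across the alkyne, and leave the epoxide and silyl ethers alone. Naming only this step and ynone 19 does not describe the aldol route that is usually drawn for pulvinones.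

Ynone 19 is cut between the ketone carbon and the alkyne carbon. This gives Weinreb amide 7 (rings A and B, fragment 1) and terminal alkyne 16 (ring D with the epoxide, fragment 2), joined through lithium acetylide 17 and chelated adduct 18. It is the most convergent cut, and the forward step must stop after one addition.

Amide 7 goes back through phenol 6 to lactone 5 by cutting the O–Si and amide C–N bonds and rejoining the phenol oxygen to the acyl carbon. Lactone 5 is an internally activated ester that masks phenol and acid together. It is cut at the lactone C–O bond and at O1′–C2′ and C4′–C4a′ of ring B, giving 2-(2,4-dihydroxyphenyl)acetic acid 1 and isoprene 2 (via 3 and 4). The substitution pattern of 1 directs the prenyl unit to the position that leads to the linear chroman.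

Alkyne 16 is traced back by C–Si cleavage to silylalkyne 15, and by removal of the epoxide oxygen to prenyl arene 14. The Shi epoxidation sets the only stereocentre on a small, neutral substrate whose prenyl group is its only electron-rich alkene. Cutting the aryl–alkyne bond of 14 gives aryl iodide 12 and ethynyltrimethylsilane 13.

Aryl iodide 12 is the silyl ether of phenol 11. Phenol 11 is cut at the aryl–CH2 bond ortho to oxygen, giving 4-iodophenol 8 (as phenoxide 10) and prenyl bromide 9. The iodine blocks the para position and later serves as the coupling handle.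

## Alternatives that were turned down

Alternative 1: the textbook disconnection at the exocyclic C5=C6 bond.
- Forward key step: aldol condensation of the C5 anion of 3-[7-(benzyloxy)-2,2-dimethylchroman-6-yl]-4-methoxyfuran-2(5H)-one A1 with 4-(benzyloxy)-3-(3-methylbut-2-en-1-yl)benzaldehyde A2, then dehydration to the O-methyl pulvinone (5Z)-3-[7-(benzyloxy)-2,2-dimethylchroman-6-yl]-5-[[4-(benzyloxy)-3-(3-methylbut-2-en-1-yl)phenyl]methylidene]-4-methoxyfuran-2(5H)-one A3.
- Turned down because the step forms one bond only and ring C must be built beforehand (glycolate acylation, Dieckmann closure, O-methylation).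
- Elimination of the aldol gives both alkene isomers and needs equilibration.
- The unmasking that follows (halide demethylation of the vinylogous ester at high temperature, benzyl removal by hydrogenolysis or a boron halide) cannot coexist with a prenyl alkene or an epoxide. The epoxidation would then fall on a free tetronic acid beside a free ortho phenol.
- The route would need about fourteen steps, with the stereocentre set last under the worst conditions.

Alternative 2: disconnection at the C3–aryl bond.
- Forward key step: Suzuki coupling of (5Z)-3-bromo-5-[[3-[[(2R)-3,3-dimethyloxiran-2-yl]methyl]-4-(triisopropylsilyloxy)phenyl]methylidene]-4-methoxyfuran-2(5H)-one A4 with 2-[2,2-dimethyl-7-(triisopropylsilyloxy)chroman-6-yl]-4,4,5,5-tetramethyl-1,3,2-dioxaborolane A5.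
- Turned down because A4 still needs the aldol sequence of Alternative 1 plus a bromination, so the coupling addresses neither ring C nor the alkene geometry.
- A5 is an electron-rich aryl boronate with an ortho oxygen, prone to protodeboronation, and it must couple at a carbon flanked by a methoxy group and a lactone carbonyl.
- The C4 methyl ether again needs nucleophilic cleavage in the presence of the epoxide.

Alternative 3: disconnection of ring B at O1′–C2′ and C3′–C4′.
- Forward key step: hetero-Diels–Alder reaction of the ortho-quinone methide methyl 2-(6-hydroxy-3-methylidene-4-oxocyclohexa-1,5-dien-1-yl)acetate A7, generated by dehydration of methyl 2-[2,4-dihydroxy-5-(hydroxymethyl)phenyl]acetate A6, with 2-methylpropene.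
- It is attractive because it closes the oxygen ring together with the adjacent C–C bond with built-in regiochemistry.
- Turned down because ring B is the cheapest ring of the target: step 1 makes it from isoprene in one flask.
- A6 needs a regioselective hydroxymethylation of its own.
- 2-Methylpropene is a gaseous, only moderately electron-rich 2π partner that calls for heat and pressure, at which A7 would dimerise.
- The hydroxyl para to the hydroxymethyl group opens a competing para-quinone methide path.
- Ring C, the real problem, stays untouched.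

Key step: step 10

Assumption: the Shi ketone derived from D-fructose is taken to give the (R)-oxirane from an aryl–CH2–CH=CMe2 alkene, as its (R,R) preference for trans- and trisubstituted alkenes implies; acid 1 is taken as a catalogue chemical.

## Route

Step 1
Reactants: 1 2-(2,4-dihydroxyphenyl)acetic acid; 2 isoprene (2-methylbuta-1,3-diene)
Product: 5 7,7-dimethyl-6,7-dihydro-5H-furo[3,2-g]chromen-2(3H)-one, via C5-prenylated acid 3 (not isolated), via chromanylacetic acid 4 (not isolated)
Conditions: 2 (1.3 equiv), sulfonic acid resin (Amberlyst 15), THF–heptane, 65 °C, sealed tube; then PhMe, reflux, Dean–Stark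
Reagents that add atoms: none
Why: Acid-catalysed Friedel–Crafts prenylation should occur at C5, the position ortho to the 4-OH and para to the 2-OH that is not flanked by two substituents; the 4-OH then adds to the prenyl alkene in the Markovnikov sense to close ring B, and azeotropic drying closes the aryl lactone, which protects the phenol and activates the acid at once.

Step 2
Reactants: 5 7,7-dimethyl-6,7-dihydro-5H-furo[3,2-g]chromen-2(3H)-one
Product: 6 2-(7-hydroxy-2,2-dimethylchroman-6-yl)-N-methoxy-N-methylacetamide
Conditions: MeNH(OMe)·HCl, AlMe3, CH2Cl2, 0 °C → rt; dilute aq. HCl work-up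
Reagents that add atoms: N,O-dimethylhydroxylamine hydrochloride, CNOC.Cl
Why: Aluminium amide aminolysis of a lactone (Weinreb amide formation) opens the aryl ester at the acyl carbon under Lewis acidic, non-basic conditions, so the acidic C3 protons of the benzofuranone are not removed and the C7′ phenol is released.

Step 3
Reactants: 6 2-(7-hydroxy-2,2-dimethylchroman-6-yl)-N-methoxy-N-methylacetamide
Product: 7 2-[2,2-dimethyl-7-(triisopropylsilyloxy)chroman-6-yl]-N-methoxy-N-methylacetamide
Conditions: iPr3SiCl, imidazole, DMF, rt
Reagents that add atoms: chlorotriisopropylsilane, CC(C)[Si](Cl)(C(C)C)C(C)C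
Why: Standard phenol silylation; the bulky triisopropylsilyl ether should resist the amidine base of step 10 and blocks attack of the ring A oxygen on the ynone or the alkyne.

Step 4
Reactants: 8 4-iodophenol; 9 prenyl bromide (1-bromo-3-methylbut-2-ene)
Product: 11 4-iodo-2-(3-methylbut-2-en-1-yl)phenol, via sodium 4-iodophenoxide 10 (not isolated)
Conditions: NaH, PhMe, 0 °C; then 9, rt
Reagents that add atoms: none
Why: ortho-C-Alkylation of a phenoxide: in toluene the sodium phenoxide 10 reacts as a tight ion pair, so the allylic bromide is delivered to the ortho carbon through a cyclic transition state and the dienone tautomerises back to the phenol; the para position is blocked by iodine.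

Step 5
Reactants: 11 4-iodo-2-(3-methylbut-2-en-1-yl)phenol
Product: 12 [4-iodo-2-(3-methylbut-2-en-1-yl)phenoxy]triisopropylsilane
Conditions: iPr3SiCl, imidazole, DMF, rt
Reagents that add atoms: chlorotriisopropylsilane, CC(C)[Si](Cl)(C(C)C)C(C)C
Why: Silylation removes the phenol nucleophile that would otherwise open the epoxide made in step 7.

Step 6
Reactants: 12 [4-iodo-2-(3-methylbut-2-en-1-yl)phenoxy]triisopropylsilane; 13 ethynyltrimethylsilane
Product: 14 trimethyl[[3-(3-methylbut-2-en-1-yl)-4-(triisopropylsilyloxy)phenyl]ethynyl]silane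
Conditions: Pd(PPh3)2Cl2 (2 mol %), CuI (4 mol %), Et3N, THF, rt
Reagents that add atoms: none
Why: Sonogashira coupling: oxidative addition of zerovalent palladium into the aryl C–I bond is fast at room temperature, and neither the prenyl alkene nor the aryl silyl ether takes part.

Step 7
Reactants: 14 trimethyl[[3-(3-methylbut-2-en-1-yl)-4-(triisopropylsilyloxy)phenyl]ethynyl]silane
Product: 15 [[3-[[(2R)-3,3-dimethyloxiran-2-yl]methyl]-4-(triisopropylsilyloxy)phenyl]ethynyl]trimethylsilane
Conditions: D-fructose-derived Shi ketone (0.3 equiv), Oxone (2KHSO5·KHSO4·K2SO4), K2CO3, Bu4NHSO4 (cat.), aq. Na2B4O7–Na2EDTA buffer, MeCN–CH2(OMe)2, 0 °C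
Reagents that add atoms: potassium peroxymonosulfate (KHSO5, the oxidant in Oxone), [K+].[O-]S(=O)(=O)OO
Why: Shi epoxidation: the chiral dioxirane transfers oxygen to the electron-rich trisubstituted alkene through a spiro transition state, and the D-fructose-derived catalyst should attack the face that gives the (R)-oxirane; the silylalkyne and the arene are not oxidised and the basic buffer keeps the epoxide intact.

Step 8
Reactants: 15 [[3-[[(2R)-3,3-dimethyloxiran-2-yl]methyl]-4-(triisopropylsilyloxy)phenyl]ethynyl]trimethylsilane
Product: 16 [2-[[(2R)-3,3-dimethyloxiran-2-yl]methyl]-4-ethynylphenoxy]triisopropylsilane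
Conditions: K2CO3 (0.2 equiv), MeOH, 0 °C
Reagents that add atoms: none
Why: Carbonate-catalysed methanolysis cleaves the C(sp)–Si bond within minutes, whereas the aryl triisopropylsilyl ether and the epoxide, which has no free phenol beside it, should survive the short, cold exposure.

Step 9
Reactants: 16 [2-[[(2R)-3,3-dimethyloxiran-2-yl]methyl]-4-ethynylphenoxy]triisopropylsilane; 7 2-[2,2-dimethyl-7-(triisopropylsilyloxy)chroman-6-yl]-N-methoxy-N-methylacetamide
Product: 19 1-[2,2-dimethyl-7-(triisopropylsilyloxy)chroman-6-yl]-4-[3-[[(2R)-3,3-dimethyloxiran-2-yl]methyl]-4-(triisopropylsilyloxy)phenyl]but-3-yn-2-one, via lithium acetylide 17 (not isolated), via tetrahedral lithium chelate 18 (not isolated)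
Conditions: n-BuLi, THF, −78 °C; then 7, −78 → −20 °C; aq. NH4Cl
Reagents that add atoms: none
Why: Weinreb ketone synthesis: acetylide 17 adds once to amide 7 and the five-membered N,O-chelate 18 holds the tetrahedral stage until the quench, so no tertiary alcohol forms; at low temperature addition should outrun enolisation of 7, and the acetylide does not open the epoxide without a Lewis acid.

Step 10
Reactants: 19 1-[2,2-dimethyl-7-(triisopropylsilyloxy)chroman-6-yl]-4-[3-[[(2R)-3,3-dimethyloxiran-2-yl]methyl]-4-(triisopropylsilyloxy)phenyl]but-3-yn-2-one; 20 carbon dioxide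
Product: 23 (5Z)-3-[2,2-dimethyl-7-(triisopropylsilyloxy)chroman-6-yl]-5-[[3-[[(2R)-3,3-dimethyloxiran-2-yl]methyl]-4-(triisopropylsilyloxy)phenyl]methylidene]-4-hydroxyfuran-2(5H)-one, via amidinium β-keto carboxylate 21 (not isolated), via alkenylsilver species 22 (not isolated)
Conditions: AgOAc (10 mol %), DBU (2 equiv), 20 (1.0 MPa), MeCN, 25 °C; cold aq. NaH2PO4 work-up
Reagents that add atoms: none
Why: The amidine base enolises the benzylic ketone CH2 (C3) and the enolate is carboxylated at carbon by 20 to give β-keto carboxylate 21 (bond C2–C3). Monovalent silver binds the triple bond and the carboxylate oxygen adds to C5 from the face opposite the metal in a 5-exo-dig closure (bond O1–C5) to give alkenylsilver 22; protodeargentation with retention and enolisation of the C4 ketone then give tetronic acid 23. The closest known reaction type is the silver-catalysed carboxylative cyclisation of conjugated alkynyl ketones with carbon dioxide to 5-ylidene tetronic acids, together with the silver-catalysed 5-exo lactonisation of (Z)-2-en-4-ynoic acids. Ring C is the only ring closed and its mode is 5-exo-dig. No stereocentre is created (C3 ends as sp2); the C5=C6 geometry is controlled by the anti addition of oxygen and silver, which places ring D cis to O1 (Z), and the remote (R)-oxirane is not touched. The step needs C- over O-carboxylation, which the reversibility of enol carbonate formation and the irreversible cyclisation of 21 should secure. It also needs 5-exo over 6-endo closure, which the silver carboxylate and the short tether of the enolised β-keto carboxylate should favour over the conjugate 6-endo path to a 2-pyranone. Silylation of both phenols removes the competing oxygen nucleophiles, and the epoxide should be inert to the base and to 20 at room temperature.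

Step 11
Reactants: 23 (5Z)-3-[2,2-dimethyl-7-(triisopropylsilyloxy)chroman-6-yl]-5-[[3-[[(2R)-3,3-dimethyloxiran-2-yl]methyl]-4-(triisopropylsilyloxy)phenyl]methylidene]-4-hydroxyfuran-2(5H)-one
Product: 24 (5Z)-5-[[3-[[(2R)-3,3-dimethyloxiran-2-yl]methyl]-4-hydroxyphenyl]methylidene]-4-hydroxy-3-(7-hydroxy-2,2-dimethylchroman-6-yl)furan-2(5H)-one
Conditions: Bu4NF–AcOH (1:1, 3 equiv), THF, 0 °C; pH 5 phosphate buffer (NaH2PO4/Na2HPO4) work-up
Reagents that add atoms: none
Why: Fluoride cleaves both aryl Si–O bonds at 0 °C and the acetic acid buffer keeps the released phenols protonated, which should prevent the ring D phenoxide from opening the oxirane; the tetronic acid is recovered from its ammonium salt by extraction at pH 5.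

## Compound list

1 | 2-(2,4-dihydroxyphenyl)acetic acid | OC(=O)Cc1ccc(O)cc1O | starting material
2 | isoprene (2-methylbuta-1,3-diene) | C=CC(C)=C | starting material
3 | 2-[2,4-dihydroxy-5-(3-methylbut-2-en-1-yl)phenyl]acetic acid | OC(=O)Cc1cc(CC=C(C)C)c(O)cc1O | intermediate (not isolated)
4 | 2-(7-hydroxy-2,2-dimethylchroman-6-yl)acetic acid | OC(=O)Cc1cc2CCC(C)(C)Oc2cc1O | intermediate (not isolated)
5 | 7,7-dimethyl-6,7-dihydro-5H-furo[3,2-g]chromen-2(3H)-one | O=C1Cc2cc3CCC(C)(C)Oc3cc2O1 | intermediate
6 | 2-(7-hydroxy-2,2-dimethylchroman-6-yl)-N-methoxy-N-methylacetamide | CON(C)C(=O)Cc1cc2CCC(C)(C)Oc2cc1O | intermediate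
7 | 2-[2,2-dimethyl-7-(triisopropylsilyloxy)chroman-6-yl]-N-methoxy-N-methylacetamide | CON(C)C(=O)Cc1cc2CCC(C)(C)Oc2cc1O[Si](C(C)C)(C(C)C)C(C)C | intermediate
8 | 4-iodophenol | Oc1ccc(I)cc1 | starting material
9 | prenyl bromide (1-bromo-3-methylbut-2-ene) | CC(C)=CCBr | starting material
10 | sodium 4-iodophenoxide | [Na+].[O-]c1ccc(I)cc1 | intermediate (not isolated)
11 | 4-iodo-2-(3-methylbut-2-en-1-yl)phenol | CC(C)=CCc1cc(I)ccc1O | intermediate
12 | [4-iodo-2-(3-methylbut-2-en-1-yl)phenoxy]triisopropylsilane | CC(C)=CCc1cc(I)ccc1O[Si](C(C)C)(C(C)C)C(C)C | intermediate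
13 | ethynyltrimethylsilane | C#C[Si](C)(C)C | starting material
14 | trimethyl[[3-(3-methylbut-2-en-1-yl)-4-(triisopropylsilyloxy)phenyl]ethynyl]silane | CC(C)=CCc1cc(C#C[Si](C)(C)C)ccc1O[Si](C(C)C)(C(C)C)C(C)C | intermediate
15 | [[3-[[(2R)-3,3-dimethyloxiran-2-yl]methyl]-4-(triisopropylsilyloxy)phenyl]ethynyl]trimethylsilane | C[Si](C)(C)C#Cc1ccc(O[Si](C(C)C)(C(C)C)C(C)C)c(C[C@H]2OC2(C)C)c1 | intermediate
16 | [2-[[(2R)-3,3-dimethyloxiran-2-yl]methyl]-4-ethynylphenoxy]triisopropylsilane | C#Cc1ccc(O[Si](C(C)C)(C(C)C)C(C)C)c(C[C@H]2OC2(C)C)c1 | intermediate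
17 | lithium acetylide of 16 | [Li]C#Cc1ccc(O[Si](C(C)C)(C(C)C)C(C)C)c(C[C@H]2OC2(C)C)c1 | intermediate (not isolated)
18 | lithium alkoxide adduct of acetylide 17 to the amide carbonyl of 7 (N,O-chelate, both epimers at the new carbon) | CON(C)C(O[Li])(Cc1cc2CCC(C)(C)Oc2cc1O[Si](C(C)C)(C(C)C)C(C)C)C#Cc1ccc(O[Si](C(C)C)(C(C)C)C(C)C)c(C[C@H]2OC2(C)C)c1 | intermediate (not isolated)
19 | 1-[2,2-dimethyl-7-(triisopropylsilyloxy)chroman-6-yl]-4-[3-[[(2R)-3,3-dimethyloxiran-2-yl]methyl]-4-(triisopropylsilyloxy)phenyl]but-3-yn-2-one | O=C(Cc1cc2CCC(C)(C)Oc2cc1O[Si](C(C)C)(C(C)C)C(C)C)C#Cc1ccc(O[Si](C(C)C)(C(C)C)C(C)C)c(C[C@H]2OC2(C)C)c1 | intermediate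
20 | carbon dioxide | O=C=O | starting material
21 | 1,8-diazabicyclo[5.4.0]undec-7-enium 2-[2,2-dimethyl-7-(triisopropylsilyloxy)chroman-6-yl]-5-[3-[[(2R)-3,3-dimethyloxiran-2-yl]methyl]-4-(triisopropylsilyloxy)phenyl]-3-oxopent-4-ynoate (both epimers at C2) | [O-]C(=O)C(C(=O)C#Cc1ccc(O[Si](C(C)C)(C(C)C)C(C)C)c(C[C@H]2OC2(C)C)c1)c1cc2CCC(C)(C)Oc2cc1O[Si](C(C)C)(C(C)C)C(C)C.C1CCC2=[NH+]CCCN2CC1 | intermediate (not isolated)
22 | (E)-alkenylsilver adduct: compound 23 with monovalent silver on C6 in place of hydrogen, trans to O1 | CC1(C)CCc2cc(C3=C(O)/C(=C(\[Ag])c4ccc(O[Si](C(C)C)(C(C)C)C(C)C)c(C[C@H]5OC5(C)C)c4)OC3=O)c(O[Si](C(C)C)(C(C)C)C(C)C)cc2O1 | intermediate (not isolated)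
23 | (5Z)-3-[2,2-dimethyl-7-(triisopropylsilyloxy)chroman-6-yl]-5-[[3-[[(2R)-3,3-dimethyloxiran-2-yl]methyl]-4-(triisopropylsilyloxy)phenyl]methylidene]-4-hydroxyfuran-2(5H)-one | CC1(C)CCc2cc(C3=C(O)/C(=C/c4ccc(O[Si](C(C)C)(C(C)C)C(C)C)c(C[C@H]5OC5(C)C)c4)OC3=O)c(O[Si](C(C)C)(C(C)C)C(C)C)cc2O1 | intermediate
24 | (5Z)-5-[[3-[[(2R)-3,3-dimethyloxiran-2-yl]methyl]-4-hydroxyphenyl]methylidene]-4-hydroxy-3-(7-hydroxy-2,2-dimethylchroman-6-yl)furan-2(5H)-one | CC1(C)CCc2cc(C3=C(O)/C(=C/c4ccc(O)c(C[C@H]5OC5(C)C)c4)OC3=O)c(O)cc2O1 | target

## Step count and risks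

Total step count: 11. Longest linear sequence: 8 steps (steps 4 to 11, from 8); the other branch runs 6 steps (steps 1 to 3, then 9 to 11).

Step 10 (key step).
- Most likely failure: ring closure in the 6-endo mode, because the distal alkyne carbon is the conjugate position of the ynone and carries an electron-rich arene.
- Also possible: slow carboxylation next to the bulky ortho silyloxy group, which leaves the enolate free to add to a second ynone; or loss of the ring D silyl group to the amidine.
- Fallback: make the tetronic acid first and the alkene last by vinylogous aldol condensation. It sets out from lactone 5 and aryl iodide 12 and comes back at 23.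
- Lactone 5 is treated with methyl glycolate and KOtBu in DMF (transesterification, then Dieckmann condensation) to give 4-hydroxy-3-(7-hydroxy-2,2-dimethylchroman-6-yl)furan-2(5H)-one F1. Its phenol is silylated (iPr3SiCl, imidazole; aqueous work-up cleaves the labile silyl tetronate) to 4-hydroxy-3-[2,2-dimethyl-7-(triisopropylsilyloxy)chroman-6-yl]furan-2(5H)-one F2.
- Iodide 12 is epoxidised under the conditions of step 7 to [2-[[(2R)-3,3-dimethyloxiran-2-yl]methyl]-4-iodophenoxy]triisopropylsilane F3; the alkene should be oxidised far faster than the iodoarene. Iodine–lithium exchange (t-BuLi, Et2O, −78 °C) and a DMF quench give 3-[[(2R)-3,3-dimethyloxiran-2-yl]methyl]-4-(triisopropylsilyloxy)benzaldehyde F4.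
- Condensation of F2 with F4 (DBU, MeCN) should give 23, the Z isomer being the thermodynamic one.

Step 11.
- Most likely failure: intramolecular opening of the oxirane by the freshly released ortho phenol or phenoxide (5-exo at the secondary carbon) during desilylation or work-up, helped by the acidity of the tetronic acid.
- Fallback: exchange silicon for acetyl before any phenol is set free, then remove the acetates without acid or base. It sets out from 23 and comes back at 24.
- CsF and Ac2O in DMF at 0 °C should trap each phenoxide as it forms and acetylate the tetronic acid, giving (5Z)-4-acetoxy-3-(7-acetoxy-2,2-dimethylchroman-6-yl)-5-[[4-acetoxy-3-[[(2R)-3,3-dimethyloxiran-2-yl]methyl]phenyl]methylidene]furan-2(5H)-one F5.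
- The three acetates are then removed by lipase-catalysed transesterification (immobilised Candida antarctica lipase B, n-BuOH, t-BuOMe, 30 °C).

Step 9.
- Most likely failure: deprotonation of the benzylic CH2 of amide 7 by the acetylide instead of addition, since the two acidities are close and the ortho silyloxy group hinders the carbonyl; conversion would then stall.
- Fallback: carbonyl addition and oxidation in place of acyl substitution. It sets out from amide 7 and comes back at 19.
- iBu2AlH (THF, −78 °C) reduces 7 to 2-[2,2-dimethyl-7-(triisopropylsilyloxy)chroman-6-yl]acetaldehyde F6.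
- Acetylide 17 adds to the more electrophilic aldehyde at −78 °C to give 1-[2,2-dimethyl-7-(triisopropylsilyloxy)chroman-6-yl]-4-[3-[[(2R)-3,3-dimethyloxiran-2-yl]methyl]-4-(triisopropylsilyloxy)phenyl]but-3-yn-2-ol F7 (both carbinol epimers serve).
- Dess–Martin periodinane (NaHCO3, CH2Cl2) oxidises F7 to 19.

Step 4.
- Most likely failure: O-alkylation and double alkylation competing with ortho C-alkylation, because the selectivity rests only on ion pairing in a non-polar solvent.
- Fallback: a sigmatropic route that can only deliver carbon to the ortho position. It sets out from 8 and comes back at 12.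
- O-Allylation (allyl bromide, K2CO3, acetone) gives 1-iodo-4-(prop-2-en-1-yloxy)benzene F8.
- Aromatic Claisen rearrangement (N,N-diethylaniline, 190 °C) gives 4-iodo-2-(prop-2-en-1-yl)phenol F9.
- Silylation (iPr3SiCl, imidazole) gives [4-iodo-2-(prop-2-en-1-yl)phenoxy]triisopropylsilane F10.
- Cross-metathesis with 2-methylbut-2-ene (second-generation Grubbs catalyst (H2IMes)(PCy3)Cl2Ru=CHPh, CH2Cl2, 40 °C) converts the allyl group into the prenyl group of 12.

Step 1.
- Most likely failure: attack of the prenyl cation at C3 between the two hydroxyls, or a second annulation, because both hydroxyls activate the ring.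
- Fallback: annulate a symmetrical arene first and add the acetic acid carbons afterwards. It sets out from isoprene 2 and comes back at 5.
- 2 is condensed under the same acid catalysis with resorcinol, whose two reactive positions are equivalent, to give 2,2-dimethylchroman-7-ol F11.
- Hydroxyalkylation with glyoxylic acid (aq. NaOH) at C6, ortho to the hydroxyl and para to the ring oxygen, gives 2-hydroxy-2-(7-hydroxy-2,2-dimethylchroman-6-yl)acetic acid F12.
- Hydrogenolysis of the benzylic hydroxyl (H2, Pd/C, AcOH) and acid-catalysed lactonisation give 5.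

## Further compounds

F1 | step 10 | 4-hydroxy-3-(7-hydroxy-2,2-dimethylchroman-6-yl)furan-2(5H)-one | O=C1OCC(O)=C1c1cc2CCC(C)(C)Oc2cc1O
F2 | step 10 | 4-hydroxy-3-[2,2-dimethyl-7-(triisopropylsilyloxy)chroman-6-yl]furan-2(5H)-one | O=C1OCC(O)=C1c1cc2CCC(C)(C)Oc2cc1O[Si](C(C)C)(C(C)C)C(C)C
F3 | step 10 | [2-[[(2R)-3,3-dimethyloxiran-2-yl]methyl]-4-iodophenoxy]triisopropylsilane | Ic1ccc(O[Si](C(C)C)(C(C)C)C(C)C)c(C[C@H]2OC2(C)C)c1
F4 | step 10 | 3-[[(2R)-3,3-dimethyloxiran-2-yl]methyl]-4-(triisopropylsilyloxy)benzaldehyde | O=Cc1ccc(O[Si](C(C)C)(C(C)C)C(C)C)c(C[C@H]2OC2(C)C)c1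
F5 | step 11 | (5Z)-4-acetoxy-3-(7-acetoxy-2,2-dimethylchroman-6-yl)-5-[[4-acetoxy-3-[[(2R)-3,3-dimethyloxiran-2-yl]methyl]phenyl]methylidene]furan-2(5H)-one | CC1(C)CCc2cc(C3=C(OC(C)=O)/C(=C/c4ccc(OC(C)=O)c(C[C@H]5OC5(C)C)c4)OC3=O)c(OC(C)=O)cc2O1
F6 | step 9 | 2-[2,2-dimethyl-7-(triisopropylsilyloxy)chroman-6-yl]acetaldehyde | O=CCc1cc2CCC(C)(C)Oc2cc1O[Si](C(C)C)(C(C)C)C(C)C
F7 | step 9 | 1-[2,2-dimethyl-7-(triisopropylsilyloxy)chroman-6-yl]-4-[3-[[(2R)-3,3-dimethyloxiran-2-yl]methyl]-4-(triisopropylsilyloxy)phenyl]but-3-yn-2-ol | OC(Cc1cc2CCC(C)(C)Oc2cc1O[Si](C(C)C)(C(C)C)C(C)C)C#Cc1ccc(O[Si](C(C)C)(C(C)C)C(C)C)c(C[C@H]2OC2(C)C)c1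
F8 | step 4 | 1-iodo-4-(prop-2-en-1-yloxy)benzene | C=CCOc1ccc(I)cc1
F9 | step 4 | 4-iodo-2-(prop-2-en-1-yl)phenol | C=CCc1cc(I)ccc1O
F10 | step 4 | [4-iodo-2-(prop-2-en-1-yl)phenoxy]triisopropylsilane | C=CCc1cc(I)ccc1O[Si](C(C)C)(C(C)C)C(C)C
F11 | step 1 | 2,2-dimethylchroman-7-ol | CC1(C)CCc2ccc(O)cc2O1
F12 | step 1 | 2-hydroxy-2-(7-hydroxy-2,2-dimethylchroman-6-yl)acetic acid | OC(C(=O)O)c1cc2CCC(C)(C)Oc2cc1O
A1 | alternative 1 | 3-[7-(benzyloxy)-2,2-dimethylchroman-6-yl]-4-methoxyfuran-2(5H)-one | COC1=C(c2cc3CCC(C)(C)Oc3cc2OCc2ccccc2)C(=O)OC1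
A2 | alternative 1 | 4-(benzyloxy)-3-(3-methylbut-2-en-1-yl)benzaldehyde | O=Cc1ccc(OCc2ccccc2)c(CC=C(C)C)c1
A3 | alternative 1 | (5Z)-3-[7-(benzyloxy)-2,2-dimethylchroman-6-yl]-5-[[4-(benzyloxy)-3-(3-methylbut-2-en-1-yl)phenyl]methylidene]-4-methoxyfuran-2(5H)-one | COC1=C(c2cc3CCC(C)(C)Oc3cc2OCc2ccccc2)C(=O)O/C1=C\c1ccc(OCc2ccccc2)c(CC=C(C)C)c1
A4 | alternative 2 | (5Z)-3-bromo-5-[[3-[[(2R)-3,3-dimethyloxiran-2-yl]methyl]-4-(triisopropylsilyloxy)phenyl]methylidene]-4-methoxyfuran-2(5H)-one | COC1=C(Br)C(=O)O/C1=C\c1ccc(O[Si](C(C)C)(C(C)C)C(C)C)c(C[C@H]2OC2(C)C)c1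
A5 | alternative 2 | 2-[2,2-dimethyl-7-(triisopropylsilyloxy)chroman-6-yl]-4,4,5,5-tetramethyl-1,3,2-dioxaborolane | CC1(C)CCc2cc(B3OC(C)(C)C(C)(C)O3)c(O[Si](C(C)C)(C(C)C)C(C)C)cc2O1
A6 | alternative 3 | methyl 2-[2,4-dihydroxy-5-(hydroxymethyl)phenyl]acetate | COC(=O)Cc1cc(CO)c(O)cc1O
A7 | alternative 3 | methyl 2-(6-hydroxy-3-methylidene-4-oxocyclohexa-1,5-dien-1-yl)acetate | COC(=O)CC1=CC(=C)C(=O)C=C1O
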